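**Plan**
1. Retrosynthesis: the silyl group on O6 and a temporary C4 carbonyl are removed first. The oxygen ring is then cut at C2–C3 (carbene C–H insertion) and at O1–C2 (Mitsunobu ether), giving an o-hydroxyacetophenone and a C43 methyl carbinol.
2. The carbinol carries C2, its methyl and the whole side chain; it comes from solanesol by excision of C1 and C2. The arene comes from 2,3-dimethylhydroquinone by C-acetylation.
3. Forward: chain ketone, then (S)-carbinol; acetophenone, then mono silyl ether; ether union; diazo transfer at the acetyl methyl; closure of the oxygen ring onto the benzene ring; removal of C4=O and of the silyl group.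
4. Enabling feature: C2 is bonded to the ring oxygen O1. In the open aryl ether it is therefore a tertiary, oxygen-activated C–H lying 1,6 to C3 once C3 is a carbene carbon held on C4a through the C4 carbonyl. The 1,5 position is O1 itself, so only six-ring closure is open.
5. Stereochemistry: lipase resolution gives the (S)-carbinol, the Mitsunobu step inverts it to the (R)-ether, and C–H insertion goes with retention to give (R) at quaternary C2. The chain alkenes keep the E geometry of solanesol.

Key step: step 9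

Remark: commercial solanesol is taken as the all-E nonaprenol. The 2,3-epoxide is made as the racemate because both of its stereocentres are destroyed in step 2.
Short names: "C43" compounds have the all-E 6,10,14,18,22,26,30,34-octamethylpentatriaconta-5,9,13,17,21,25,29,33-octaene skeleton numbered from the oxygenated end. "C41 chain" is the (3E,7E,11E,15E,19E,23E,27E)-4,8,12,16,20,24,28,32-octamethyltritriaconta-3,7,11,15,19,23,27,31-octaen-1-yl group.

**Step 1**
Reactants: 1 solanesol
Product: 2 2,3-epoxysolanesol (racemic trans epoxide)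
Conditions: VO(acac)2 (cat.), t-BuOOH, toluene, 0 °C to rt
Reagents that add atoms: tert-butyl hydroperoxide CC(C)(C)OO
Why: Hydroxyl-directed vanadium-catalysed epoxidation delivers oxygen only to the alkene next to the bound allylic alkoxide, so the eight isolated trisubstituted alkenes should stay intact.

**Step 2**
Reactants: 2 2,3-epoxysolanesol
Product: 4 C43 methyl ketone (all-E octaprenylacetone), via solanesol 1,2,3-triol 3 (not isolated)
Conditions: H5IO6 (2.2 equiv), THF/Et2O/H2O, 0 °C
Reagents that add atoms: water O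
Why: Periodic acid opens the epoxide with water to the triol and cleaves both glycol bonds (Malaprade cleavage), which excises C1 and C2 of solanesol and leaves the methyl ketone without touching isolated alkenes.

**Step 3**
Reactants: 4 C43 methyl ketone
Product: 5 racemic C43 carbinol (C43 octaen-2-ol)
Conditions: NaBH4, MeOH/THF, 0 °C
Reagents that add atoms: none
Why: Borohydride reduction of an unhindered methyl ketone is chemoselective over the alkenes and gives the racemate that step 4 resolves.

**Step 4**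
Reactants: 5 racemic C43 carbinol
Product: 6 (S)-C43 carbinol
Conditions: Candida antarctica lipase B (immobilised), vinyl acetate, hexane, 35 °C, stopped just past half conversion; chromatography
Reagents that add atoms: none
Why: In this lipase-catalysed kinetic resolution by transesterification the enzyme acylates the (R)-enantiomer of methyl carbinols (methyl in the small pocket, long chain toward the solvent), so the alcohol left unreacted should be the (S)-enantiomer, separable from the (R)-acetate.

**Step 5**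
Reactants: 7 2,3-dimethylhydroquinone
Product: 8 1-(2,5-dihydroxy-3,4-dimethylphenyl)ethan-1-one
Conditions: AcOH, BF3·OEt2, 100 °C
Reagents that add atoms: acetic acid CC(=O)O
Why: Boron trifluoride-mediated C-acylation (Friedel–Crafts/Fries type) occurs ortho to a hydroxyl; the two free ring positions are equivalent, and the ketone deactivates the ring against a second acylation.

**Step 6**
Reactants: 8 1-(2,5-dihydroxy-3,4-dimethylphenyl)ethan-1-one
Product: 9 1-[5-(tert-butyldimethylsilyloxy)-2-hydroxy-3,4-dimethylphenyl]ethan-1-one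
Conditions: TBSCl (1 equiv), imidazole, DMF, 0 °C
Reagents that add atoms: tert-butyldimethylsilyl chloride CC(C)(C)[Si](C)(C)Cl
Why: The 2-hydroxyl is hydrogen-bonded to the ketone and flanked on both sides, so one equivalent of silyl chloride should react at the free 5-hydroxyl.

**Step 7**
Reactants: 6 (S)-C43 carbinol; 9 mono-silylated acetophenone (used in excess)
Product: 10 (R)-aryl ether ketone, 1-[5-(tert-butyldimethylsilyloxy)-3,4-dimethyl-2-{[(2R)-C43 octaen-2-yl]oxy}phenyl]ethan-1-one
Conditions: PPh3, DIAD, THF, 0 °C to rt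
Reagents that add atoms: none
Why: In the Mitsunobu etherification the alkoxyphosphonium ion from 6 is displaced by the acidic, ketone-activated phenol in an SN2 step with inversion, turning the (S)-carbinol into the (R)-aryl ether.

**Step 8**
Reactants: 10 (R)-aryl ether ketone
Product: 12 (R)-diazoketone, 2-diazo-1-[5-(tert-butyldimethylsilyloxy)-3,4-dimethyl-2-{[(2R)-C43 octaen-2-yl]oxy}phenyl]ethan-1-one, via trifluoroacetyl diketone 11 (not isolated)
Conditions: LiN(SiMe3)2, THF, −78 °C, then CF3CO2CH2CF3; then MsN3, Et3N, H2O, MeCN, rt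
Reagents that add atoms: 2,2,2-trifluoroethyl trifluoroacetate O=C(OCC(F)(F)F)C(F)(F)F (its acyl group stays only in 11); methanesulfonyl azide CS(=O)(=O)N=[N+]=[N-]
Why: In this detrifluoroacetylative diazo transfer, trifluoroacetylation of the methyl ketone enolate activates the only enolisable position for transfer of N2 from the sulfonyl azide, and the ether stereocentre has no acidic hydrogen and is untouched.

**Step 9**
Reactants: 12 (R)-diazoketone
Product: 13 (2R)-6-(tert-butyldimethylsilyloxy)-2,7,8-trimethyl-2-(C41 chain)chroman-4-one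
Conditions: Rh2(OAc)4 (1 mol %), CH2Cl2, reflux, slow addition of 12, high dilution
Reagents that add atoms: none
Why: Loss of N2 from 12 at the dirhodium core gives an electrophilic acyl carbene on the carbon that becomes C3, and this inserts into the tertiary C–H of the future C2, a bond made electron-rich by the adjacent ether oxygen O1, through a concerted three-centre C–H–C transition state. The closest known reaction type is the dirhodium-carboxylate-catalysed intramolecular C–H insertion of 2-alkoxyphenyl diazomethyl ketones to chroman-4-ones, combined with the retentive insertion known for stereogenic tertiary C–H bonds. The oxygen ring (a dihydropyranone) closes by 1,6-insertion through a six-membered arrangement, because the normally preferred 1,5 position is O1 itself. The new quaternary stereocentre C2 is controlled by the (R)-methine already present in 12: insertion goes with retention, and C3 takes the place of the hydrogen. The step needs chemoselectivity for this C–H bond over oxonium ylide formation at O1 and over cyclopropanation of the eight chain alkenes. This is secured by the carboxylate catalyst class (which gives insertion where copper catalysts give ylide products), by the absence of an allyl or benzyl group on O1 that could migrate, by the proximity and activation of the α-oxy methine, and by slow addition at high dilution.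

**Step 10**
Reactants: 13 (2R)-chroman-4-one
Product: 14 tosylhydrazone of 13 (C=N geometry not defined)
Conditions: TsNHNH2, EtOH/THF, 60 °C
Reagents that add atoms: p-toluenesulfonyl hydrazide Cc1ccc(cc1)S(=O)(=O)NN
Why: The aryl ketone condenses with the hydrazide under neutral conditions, with no base present that could open the chromanone by retro-oxa-Michael reaction and racemise C2.

**Step 11**
Reactants: 14 tosylhydrazone
Product: 17 plastochromanol 8 tert-butyldimethylsilyl ether, via N-boryl tosylhydrazine 15 (not isolated), via monoalkyl diazene 16 (not isolated)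
Conditions: catecholborane, CHCl3, 0 °C to rt; then NaOAc·3H2O, reflux
Reagents that add atoms: catecholborane B1Oc2ccccc2O1 (its atoms stay only in 15)
Why: Catecholborane adds hydride to C=N and acetate then triggers loss of sulfinate to a diazene that expels N2, which leaves CH2 at C4 without any cationic intermediate that a chain alkene could trap; catecholborane should not hydroborate trisubstituted alkenes at this temperature.

**Step 12**
Reactants: 17 plastochromanol 8 tert-butyldimethylsilyl ether
Product: 18 plastochromanol 8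
Conditions: TBAF, THF, 0 °C, argon
Reagents that add atoms: none
Why: Fluoride cleaves the aryl silyl ether under non-acidic, non-reducing conditions that the polyene and the C2 stereocentre tolerate.

**Compound list**
1 | solanesol, (2E,6E,10E,14E,18E,22E,26E,30E)-3,7,11,15,19,23,27,31,35-nonamethylhexatriaconta-2,6,10,14,18,22,26,30,34-nonaen-1-ol | CC(C)=CCC/C(C)=C/CC/C(C)=C/CC/C(C)=C/CC/C(C)=C/CC/C(C)=C/CC/C(C)=C/CC/C(C)=C/CC/C(C)=C/CO | starting material
2 | 2,3-epoxysolanesol, racemic trans epoxide (2RS,3RS), other eight alkenes unchanged | CC(C)=CCC/C(C)=C/CC/C(C)=C/CC/C(C)=C/CC/C(C)=C/CC/C(C)=C/CC/C(C)=C/CC/C(C)=C/CCC1(C)OC1CO | intermediate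
3 | solanesol 1,2,3-triol (2,3-dihydroxy-2,3-dihydrosolanesol, stereoisomer mixture) | CC(C)=CCC/C(C)=C/CC/C(C)=C/CC/C(C)=C/CC/C(C)=C/CC/C(C)=C/CC/C(C)=C/CC/C(C)=C/CCC(C)(O)C(O)CO | intermediate (not isolated)
4 | (5E,9E,13E,17E,21E,25E,29E)-6,10,14,18,22,26,30,34-octamethylpentatriaconta-5,9,13,17,21,25,29,33-octaen-2-one | CC(C)=CCC/C(C)=C/CC/C(C)=C/CC/C(C)=C/CC/C(C)=C/CC/C(C)=C/CC/C(C)=C/CC/C(C)=C/CCC(C)=O | intermediate
5 | racemic (5E,9E,13E,17E,21E,25E,29E)-6,10,14,18,22,26,30,34-octamethylpentatriaconta-5,9,13,17,21,25,29,33-octaen-2-ol | CC(C)=CCC/C(C)=C/CC/C(C)=C/CC/C(C)=C/CC/C(C)=C/CC/C(C)=C/CC/C(C)=C/CC/C(C)=C/CCC(C)O | intermediate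
6 | (2S,5E,9E,13E,17E,21E,25E,29E)-6,10,14,18,22,26,30,34-octamethylpentatriaconta-5,9,13,17,21,25,29,33-octaen-2-ol | CC(C)=CCC/C(C)=C/CC/C(C)=C/CC/C(C)=C/CC/C(C)=C/CC/C(C)=C/CC/C(C)=C/CC/C(C)=C/CC[C@H](C)O | intermediate
7 | 2,3-dimethylhydroquinone (2,3-dimethylbenzene-1,4-diol) | Cc1c(C)c(O)ccc1O | starting material
8 | 1-(2,5-dihydroxy-3,4-dimethylphenyl)ethan-1-one | CC(=O)c1cc(O)c(C)c(C)c1O | intermediate
9 | 1-[5-(tert-butyldimethylsilyloxy)-2-hydroxy-3,4-dimethylphenyl]ethan-1-one | CC(=O)c1cc(O[Si](C)(C)C(C)(C)C)c(C)c(C)c1O | intermediate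
10 | 1-[5-(tert-butyldimethylsilyloxy)-3,4-dimethyl-2-{[(2R,5E,9E,13E,17E,21E,25E,29E)-6,10,14,18,22,26,30,34-octamethylpentatriaconta-5,9,13,17,21,25,29,33-octaen-2-yl]oxy}phenyl]ethan-1-one | CC(C)=CCC/C(C)=C/CC/C(C)=C/CC/C(C)=C/CC/C(C)=C/CC/C(C)=C/CC/C(C)=C/CC/C(C)=C/CC[C@@H](C)Oc1c(C)c(C)c(O[Si](C)(C)C(C)(C)C)cc1C(C)=O | intermediate
11 | 4,4,4-trifluoro-1-[aryl of 10]butane-1,3-dione (trifluoroacetyl diketone, R ether centre retained) | CC(C)=CCC/C(C)=C/CC/C(C)=C/CC/C(C)=C/CC/C(C)=C/CC/C(C)=C/CC/C(C)=C/CC/C(C)=C/CC[C@@H](C)Oc1c(C)c(C)c(O[Si](C)(C)C(C)(C)C)cc1C(=O)CC(=O)C(F)(F)F | intermediate (not isolated)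
12 | 2-diazo-1-[5-(tert-butyldimethylsilyloxy)-3,4-dimethyl-2-{[(2R)-C43 octaen-2-yl]oxy}phenyl]ethan-1-one | CC(C)=CCC/C(C)=C/CC/C(C)=C/CC/C(C)=C/CC/C(C)=C/CC/C(C)=C/CC/C(C)=C/CC/C(C)=C/CC[C@@H](C)Oc1c(C)c(C)c(O[Si](C)(C)C(C)(C)C)cc1C(=O)C=[N+]=[N-] | intermediate
13 | (2R)-6-(tert-butyldimethylsilyloxy)-2,7,8-trimethyl-2-[(3E,7E,11E,15E,19E,23E,27E)-4,8,12,16,20,24,28,32-octamethyltritriaconta-3,7,11,15,19,23,27,31-octaen-1-yl]chroman-4-one | CC(C)=CCC/C(C)=C/CC/C(C)=C/CC/C(C)=C/CC/C(C)=C/CC/C(C)=C/CC/C(C)=C/CC/C(C)=C/CC[C@]1(C)CC(=O)c2cc(O[Si](C)(C)C(C)(C)C)c(C)c(C)c2O1 | intermediate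
14 | 4-(p-toluenesulfonylhydrazono) derivative of 13 (tosylhydrazone, 2R) | CC(C)=CCC/C(C)=C/CC/C(C)=C/CC/C(C)=C/CC/C(C)=C/CC/C(C)=C/CC/C(C)=C/CC/C(C)=C/CC[C@]1(C)CC(=NNS(=O)(=O)c3ccc(C)cc3)c2cc(O[Si](C)(C)C(C)(C)C)c(C)c(C)c2O1 | intermediate
15 | 4-[N-(1,3,2-benzodioxaborol-2-yl)-N'-tosylhydrazino]chroman from 14 (2R, C4 epimers) | CC(C)=CCC/C(C)=C/CC/C(C)=C/CC/C(C)=C/CC/C(C)=C/CC/C(C)=C/CC/C(C)=C/CC/C(C)=C/CC[C@]1(C)CC(N(NS(=O)(=O)c3ccc(C)cc3)B3Oc4ccccc4O3)c2cc(O[Si](C)(C)C(C)(C)C)c(C)c(C)c2O1 | intermediate (not isolated)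
16 | 4-diazenylchroman from 15 (monoalkyl diazene, 2R) | CC(C)=CCC/C(C)=C/CC/C(C)=C/CC/C(C)=C/CC/C(C)=C/CC/C(C)=C/CC/C(C)=C/CC/C(C)=C/CC[C@]1(C)CC(N=N)c2cc(O[Si](C)(C)C(C)(C)C)c(C)c(C)c2O1 | intermediate (not isolated)
17 | (2R)-6-(tert-butyldimethylsilyloxy)-2,7,8-trimethyl-2-(C41 chain)chroman (plastochromanol 8 silyl ether) | CC(C)=CCC/C(C)=C/CC/C(C)=C/CC/C(C)=C/CC/C(C)=C/CC/C(C)=C/CC/C(C)=C/CC/C(C)=C/CC[C@]1(C)CCc2cc(O[Si](C)(C)C(C)(C)C)c(C)c(C)c2O1 | intermediate
18 | plastochromanol 8, (2R)-2,7,8-trimethyl-2-[(3E,7E,11E,15E,19E,23E,27E)-4,8,12,16,20,24,28,32-octamethyltritriaconta-3,7,11,15,19,23,27,31-octaen-1-yl]chroman-6-ol | CC(C)=CCC/C(C)=C/CC/C(C)=C/CC/C(C)=C/CC/C(C)=C/CC/C(C)=C/CC/C(C)=C/CC/C(C)=C/CC[C@]1(C)CCc2cc(O)c(C)c(C)c2O1 | target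

**Step count**
Total: 12 steps. Longest linear sequence: 10 steps (1–4, then 7–12).

**Steps most likely to fail, with fallbacks**

Step 9 (ring-closing C–H insertion). The carbene may be intercepted by the ether oxygen O1 (oxonium ylide formation, then alkyl shift or elimination) or by chain alkenes (cyclopropanation). The fallback builds the oxygen ring by Kabbe condensation, setting out from acetophenone 8 and ketone 4. Pyrrolidine in toluene with removal of water (enamine aldol, dehydration, oxa-Michael closure) should give the racemic 6-hydroxy-2,7,8-trimethyl-2-(C41 chain)chroman-4-one F1. Silylation under the conditions of step 6 should give the racemic silyl ether F2. Preparative chromatography on a chiral stationary phase should then deliver the (R)-enantiomer, and the route is rejoined at 13.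

Step 7 (Mitsunobu etherification). The phenol is hindered on both sides and hydrogen-bonded to the ketone, so displacement may be slow and elimination of the activated alcohol may take over. The fallback sets out from 6: MsCl and Et3N in CH2Cl2 at 0 °C should give, with retention, the (S)-C43 carbinol methanesulfonate F3. Displacement of F3 by the cesium phenoxide of 9 (Cs2CO3, DMF, 50 °C), a Williamson etherification with inversion in a solvent that breaks the internal hydrogen bond, comes back to the route at 10.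

Step 11 (removal of the C4 oxygen). The hydrazone may eliminate toward the chromene instead of being reduced, or reduction may stall at the hindered aryl C=N bond. The fallback sets out from 13. NaBH4 in MeOH/THF should give the (2R)-chroman-4-ol F4 as a mixture of C4 epimers. Burgess reagent in toluene at 50 °C should dehydrate it to the (2R)-2H-chromene F5. Sodium in ethanol should then reduce only the styrene-type C3=C4 bond, and the ethoxide formed should remove the silyl group, so the sequence comes back directly at 18.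

**Further compounds**
F1 | step 9 | racemic 6-hydroxy-2,7,8-trimethyl-2-(C41 chain)chroman-4-one | CC(C)=CCC/C(C)=C/CC/C(C)=C/CC/C(C)=C/CC/C(C)=C/CC/C(C)=C/CC/C(C)=C/CC/C(C)=C/CCC1(C)CC(=O)c2cc(O)c(C)c(C)c2O1
F2 | step 9 | racemic 6-(tert-butyldimethylsilyloxy)-2,7,8-trimethyl-2-(C41 chain)chroman-4-one | CC(C)=CCC/C(C)=C/CC/C(C)=C/CC/C(C)=C/CC/C(C)=C/CC/C(C)=C/CC/C(C)=C/CC/C(C)=C/CCC1(C)CC(=O)c2cc(O[Si](C)(C)C(C)(C)C)c(C)c(C)c2O1
F3 | step 7 | (2S)-C43 octaen-2-yl methanesulfonate | CC(C)=CCC/C(C)=C/CC/C(C)=C/CC/C(C)=C/CC/C(C)=C/CC/C(C)=C/CC/C(C)=C/CC/C(C)=C/CC[C@H](C)OS(C)(=O)=O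
F4 | step 11 | (2R)-6-(tert-butyldimethylsilyloxy)-2,7,8-trimethyl-2-(C41 chain)chroman-4-ol (C4 epimers) | CC(C)=CCC/C(C)=C/CC/C(C)=C/CC/C(C)=C/CC/C(C)=C/CC/C(C)=C/CC/C(C)=C/CC/C(C)=C/CC[C@]1(C)CC(O)c2cc(O[Si](C)(C)C(C)(C)C)c(C)c(C)c2O1
F5 | step 11 | (2R)-6-(tert-butyldimethylsilyloxy)-2,7,8-trimethyl-2-(C41 chain)-2H-chromene | CC(C)=CCC/C(C)=C/CC/C(C)=C/CC/C(C)=C/CC/C(C)=C/CC/C(C)=C/CC/C(C)=C/CC/C(C)=C/CC[C@]1(C)C=Cc2cc(O[Si](C)(C)C(C)(C)C)c(C)c(C)c2O1
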